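If these flasks are run again, the thing to watch is the ratio of partner to target.

| setting | delta | north-east | north-west | west |
|---|---|---|---|---|
| starting material | 0.091 M | 0.091 M | 0.091 M | 0.091 M |
| partner | 0.11 M | 0.0546 M | 0.0546 M | 0.0546 M |
| second substrate | 0.0182 M | 0.0182 M | 0.0182 M | 0.0182 M |
| protic impurity | 0.0273 M | 0.0273 M | 0.0273 M | 0.0273 M |
| temperature | 20 °C |  | 20 °C | 35 °C |
| remark | run made earlier | at 35 °C until 20 h, from then on at 20 °C |  |  |
| time |  | 2.5 d | 2.5 d | 2.5 d |

- in percentages every species weighs as the starting material in it: one side product counts as two
- the analysis behind the earlier runs scatters by 0.5 percentage points, standard deviation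
- candidate steps: partner + protic impurity -> quenched reagent; second substrate + partner -> second product; starting material + partner -> target; starting material + target -> side product; starting material + second substrate -> cross product
- the earlier runs do not show what temperature does; that part of a forecast is a guess

1. the flask with the highest amount of target, in percent of the starting material charged ("all alike" if they lie within 1.5 percentage points) (north-east / north-west / west / all alike)
2. final target, as a percentage of the starting material charged, in north-east
3. final target, as a percentage of the starting material charged, in north-west
4. final target, as a percentage of the starting material charged, in west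

- delta (time / h: target / %, starting material / %): 0.333: 1.9, 98.5; 1.00: 4.5, 95.1; 1.50: 7.8, 92.8; 2.50: 10.1, 89.5; 4.00: 15.8, 82.7; 5.00: 16.9, 80.8; 6.00: 19.4, 76.6

(readings scatter by 0.5 percentage points)

I wrote A, B and P for starting material, partner and target. Target is made at k_m·A·B and used at k_u·A·P, so A cancels: made over used is B/(sP), with s = k_u/k_m.

I read s from the table. The top row sums A and P to 100 %, so this end shows no loss. The bottom row sums to 96.0 %, a gap g of 4 percentage points. Side product counts double, so g is 2 times the target used, and the target made was F = 21.4 %.

I assumed second substrate took its partner first, and I left protic impurity out of this balance. Partner then stood near 90.2 % of the charge of A on average. While B barely moves, g = s·F·F/B, so s came to 0.788, the selectivity factor. The row at 4.00 h gives 0.507, lower than the bottom row. Its gap is smaller against the same scatter of 0.5 points, so I kept the bottom row.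

At the other end, target peaks where B = sP. Joining the ends gives a peak of b·s^(s/(1−s)), where b is partner charge less second substrate. In north-west, b is 40.0 % of A, so I expected a peak near 16.5 %. The rows stand at 20 °C, so they give no s for 35 °C.

The forecast took s near 0.6, where I had 0.788. It counted about 0.027 M of partner surviving the quench, where my b is 0.0364 M. It held that “partner is limiting”, which makes partner the limiting reagent. It named north-west, with 7.5 % in north-east, 12.5 % in north-west and 3.5 % in west.

The flasks gave 6.38 % in north-east, 13.5 % in north-west and 1.56 % in west, so north-west led, as forecast.

    partner + protic impurity → quenched reagent (k = 0.0230 L mol⁻¹ min⁻¹, Ea = 81.0 kJ mol⁻¹)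
    second substrate + partner → second product (k = 0.210 L mol⁻¹ min⁻¹, Ea = 60.0 kJ mol⁻¹)
    starting material + partner → target (k = 0.0240 L mol⁻¹ min⁻¹, Ea = 56.0 kJ mol⁻¹)
    starting material + target → side product (k = 0.0230 L mol⁻¹ min⁻¹, Ea = 70.0 kJ mol⁻¹)
    starting material + second substrate → cross product (k = 0.00190 L mol⁻¹ min⁻¹, Ea = 68.0 kJ mol⁻¹)
    (constants at 35 °C)

Target in north-west stood at 16.8 % after 1.25 d, then fell to 13.5 %. There B/(sP) ended at 0.363, below one. The neighbour of west, charged with 0.055 M of starting material, ended with 10.2 % target against 1.56 % in west. Its partner stood at 1.68 % of its charge. With s carried over from 20 °C, though this flask stood at 35 °C, B/(sP) was 0.208, also below one, and side product held 63.8 %.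

The readings are calculated with constants of no real substance; noise was put on by code.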